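Rings A and C are removed together by cutting C4a–C8a and O1–C2 at the same time. Two features of the target make this possible. Ring A is a phloroglucinol bearing the C4 acyl carbon on C4a, which is the folding pattern of a tetraketide, and the oxygen on C8a can reach C2 through a six-membered ring. The precursor is a 4-hydroxy-2-pyrone whose C6 carries a CH2–CO–C(=CH2)–aryl chain with ring B complete. One treatment with magnesium methoxide opens the lactone, recloses the chain as the acylphloroglucinol and lets a phenoxide add to the vinyl ketone, giving the racemic isoflavanone. C3 is fixed afterwards by catalytic enantioselective protonation of an enol silane.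

Key step: step 8

Numbering and shorthand: isoflavanone numbering is used (O1, C2, C3, C4, C4a, C5–C8, C8a; ring B primed). Ar = 4-methoxy-2,3-bis(methoxymethoxy)-5-(3-methylbut-2-en-1-yl)phenyl.

Assumption: the sense of induction of the chiral acid in step 11 cannot be derived safely from simpler 2-arylcycloalkanones. The (S)-BINOL-derived catalyst is written, and its equally available antipode is used if a pilot run shows the opposite sense.

Design remarks:
- The cascade precursor holds an acidic, C-nucleophilic pyrone next to a vinyl ketone. It is therefore made in the step directly before the cascade and is not stored.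
- The ring-B acetals are removed while the material is still racemic. Once C3 is set, only a cold methanolysis follows.

Step 1
Reactants: 1 2,3-dihydroxy-4-methoxybenzaldehyde
Product: 2 5-bromo-2,3-dihydroxy-4-methoxybenzaldehyde
Conditions: Br2 (1.0 equiv), NaOAc, AcOH, rt
Reagents that add atoms: bromine, BrBr
Why: Electrophilic aromatic bromination should go to C5, which is para to the C2 hydroxyl, ortho to the methoxy group and meta to the formyl group, whereas C6 is activated by one oxygen only and lies ortho to the aldehyde.

Step 2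
Reactants: 2 5-bromo-2,3-dihydroxy-4-methoxybenzaldehyde
Product: 3 5-bromo-4-methoxy-2,3-bis(methoxymethoxy)benzaldehyde
Conditions: MOMCl (3 equiv), i-Pr2NEt, CH2Cl2, 0 °C → rt
Reagents that add atoms: chloromethyl methyl ether, COCCl
Why: Williamson-type O-alkylation converts both phenols into MOM acetals, which tolerate every basic, organometallic and oxidative operation up to step 9.

Step 3
Reactants: 3 5-bromo-4-methoxy-2,3-bis(methoxymethoxy)benzaldehyde; 4 tributyl(3-methylbut-2-en-1-yl)stannane
Product: 5 4-methoxy-2,3-bis(methoxymethoxy)-5-(3-methylbut-2-en-1-yl)benzaldehyde (ArCHO)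
Conditions: Pd(PPh3)4 (5 mol %), DMF, 100 °C
Reagents that add atoms: tributyl(3-methylbut-2-en-1-yl)stannane (4), CCCC[Sn](CCCC)(CCCC)CC=C(C)C
Why: Stille cross-coupling tolerates the free aldehyde, and with prenylstannanes reductive elimination normally takes place at the unsubstituted allyl terminus, so the linear prenyl arene should result.

Step 4
Reactants: 5 ArCHO
Product: 6 racemic 2-Ar-oxirane
Conditions: Me3S+ I−, NaH, DMSO–THF, 0 °C → rt
Reagents that add atoms: trimethylsulfonium iodide, C[S+](C)C.[I-]
Why: In the Corey–Chaykovsky epoxidation the unstabilised sulfur ylide adds to the non-enolisable aldehyde and the betaine closes to the terminal epoxide under basic conditions harmless to acetals and alkene, and the new centre is racemic and is erased in step 5.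

Step 5
Reactants: 6 racemic 2-Ar-oxirane
Product: 8 2-Ar-prop-2-enal (2-arylacrolein), via arylacetaldehyde 7 (not isolated)
Conditions: BF3·OEt2 (10 mol %), CH2Cl2, −78 → −30 °C; then Et3N, CH2=NMe2+ I−, → rt
Reagents that add atoms: N,N-dimethylmethyleneiminium iodide (Eschenmoser's salt), C=[N+](C)C.[I-]
Why: A Meinwald rearrangement (benzylic C–O ionisation assisted by the ortho and para oxygens, then 1,2-hydride shift) is followed in the same flask by Mannich α-methylenation and amine elimination, so the fragile arylacetaldehyde is never handled.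

Step 6
Reactants: 9 4-hydroxy-6-methyl-2H-pyran-2-one; 8 2-Ar-prop-2-enal
Product: 11 racemic 4-hydroxy-6-(3-Ar-2-hydroxybut-3-en-1-yl)-2H-pyran-2-one, via dilithiated pyrone 10 (not isolated)
Conditions: 9 (1.3 equiv), LDA (2.05 equiv per 9), THF–DMPU, −78 → −20 °C; 8, −78 °C; AcOH, −78 °C
Reagents that add atoms: 4-hydroxy-6-methyl-2H-pyran-2-one (9), Cc1cc(O)cc(=O)o1
Why: In this aldol-type addition the pyrone dianion reacts at its more basic C6-methylene terminus, the aldehyde has no α-hydrogen to lose, and the lithium dienolate at −78 °C should add 1,2 under kinetic control to a racemic carbinol whose centre is removed in step 7.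

Step 7
Reactants: 11 racemic 4-hydroxy-6-(3-Ar-2-hydroxybut-3-en-1-yl)-2H-pyran-2-one
Product: 12 4-hydroxy-6-(3-Ar-2-oxobut-3-en-1-yl)-2H-pyran-2-one
Conditions: IBX (1.5 equiv), DMSO–THF, rt; extractive work-up, used at once
Reagents that add atoms: none
Why: IBX oxidation of the secondary allylic alcohol is chosen because this reagent is established for β-hydroxy carbonyl to 1,3-dicarbonyl oxidations, needs no base, does not attack the activated methylene at room temperature and leaves alkene, MOM groups and arene alone.

Step 8
Reactants: 12 4-hydroxy-6-(3-Ar-2-oxobut-3-en-1-yl)-2H-pyran-2-one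
Product: 15 racemic 5,7-dihydroxy-3-Ar-chroman-4-one (2',3'-bis-O-MOM isoflavanone), via trioxo ester 13 (not isolated), via acylphloroglucinol enone 14 (not isolated)
Conditions: Mg(OMe)2 (8 equiv), dry MeOH (5 mM), Ar, 0 °C → reflux; cold 0.5 M HCl to pH 4
Reagents that add atoms: none
Why: Proposed new method: methoxide held on magnesium opens the lactone of 12 at the carbon that becomes C8a to give the chelated 3,5,7-trioxo ester 13, the carbanion at C4a (flanked by the C4 and C5 carbonyls) attacks that ester carbon with loss of methoxide, and enolisation of the resulting triketone delivers the aromatic ketone 14, whose ortho phenoxide adds to C2 of the vinyl ketone to give 15. The closest known reaction types are the magnesium methoxide Claisen cyclisation of 6-(2-oxoalkyl)-4-hydroxy-2-pyrones and 3,5,7-triketo esters to acylphloroglucinols and the oxa-Michael closure of 2-hydroxyphenyl 1-arylvinyl ketones met in the classical deoxybenzoin–formaldehyde isoflavanone synthesis; new is their combination on a polyketide chain that already carries the vinyl ketone. Ring A closes in a 6-(enolexo)-exo-trig mode and ring C in a 6-endo-trig mode, and because the two ortho oxygens of 14 are equivalent by rotation about C4–C4a there is no regiochemical question. C3 becomes stereogenic only on protonation of the final magnesium enolate, no element controls it, and 15 is racemic by design. The step needs Claisen (C4a onto the ester) instead of aldol (C8 onto C4) folding, which chelation of the dicarbonyl units by Mg2+ in dry methanol and the low electrophilicity of the cross-conjugated, aryl-shielded C4 ketone should secure. It also needs the carbon nucleophiles of the chain and of other molecules to spare C2, which high dilution and the reversible conjugate addition of methanol (keeping little free enone present until the phenoxide exists) should secure, while the MOM groups leave ring A as the only source of phenoxide.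

Step 9
Reactants: 15 racemic 5,7-dihydroxy-3-Ar-chroman-4-one
Product: 16 racemic 3-[2,3-dihydroxy-4-methoxy-5-(3-methylbut-2-en-1-yl)phenyl]-5,7-dihydroxychroman-4-one
Conditions: HCl (1.25 M in MeOH), MeOH–THF, rt → 40 °C
Reagents that add atoms: none
Why: Acid-catalysed acetal exchange with methanol cleaves both MOM groups while the material is still racemic, so enolisation at C3 costs nothing, the prenyl group has no ortho hydroxyl to cyclise onto and the 5-OH-chelated ketone should resist cyclodehydration with the 2'-OH.

Step 10
Reactants: 16 racemic tetraphenol isoflavanone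
Product: 17 3-[4-methoxy-5-(3-methylbut-2-en-1-yl)-2,3-bis(trimethylsilyloxy)phenyl]-4,5,7-tris(trimethylsilyloxy)-2H-chromene
Conditions: Et3N (10 equiv), TMSOTf (6.5 equiv), CH2Cl2, 0 °C → rt; pentane trituration, filtration under Ar
Reagents that add atoms: trimethylsilyl trifluoromethanesulfonate, C[Si](C)(C)OS(=O)(=O)C(F)(F)F
Why: Soft enolisation and O-silylation with TMSOTf–Et3N caps the four phenols at once and removes the benzylic C3–H from the O-silylated ketone, giving the only possible (endocyclic, tetrasubstituted C3=C4) silyl enol ether and thereby deleting the racemic centre.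

Step 11
Reactants: 17 pentakis-TMS 2H-chromene
Product: 19 (3R)-3-[2,3-dihydroxy-4-methoxy-5-(3-methylbut-2-en-1-yl)phenyl]-5,7-dihydroxychroman-4-one, via tetrakis-TMS (R)-ketone 18 (not isolated)
Conditions: (S)-3,3'-bis(2,4,6-triisopropylphenyl)-BINOL N-triflyl thiophosphoramide (5 mol %), PhOH (1.1 equiv), toluene, −20 °C → rt; then MeOH, 0 °C
Reagents that add atoms: none
Why: This is the catalytic enantioselective protonation of a silyl enol ether of a cyclic α-aryl ketone by a chiral Brønsted acid with phenol as stoichiometric proton source, in which the confined ion pair should deliver the proton to the Si face of C3 and so set 3R, after which the aryl silyl ethers fall off by acid-catalysed methanolysis at 0 °C, too mild to enolise the ketone.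

Compound list
1 | 2,3-dihydroxy-4-methoxybenzaldehyde | COc1ccc(C=O)c(O)c1O | starting material
2 | 5-bromo-2,3-dihydroxy-4-methoxybenzaldehyde | COc1c(Br)cc(C=O)c(O)c1O | intermediate
3 | 5-bromo-4-methoxy-2,3-bis(methoxymethoxy)benzaldehyde | COc1c(Br)cc(C=O)c(OCOC)c1OCOC | intermediate
4 | tributyl(3-methylbut-2-en-1-yl)stannane | CCCC[Sn](CCCC)(CCCC)CC=C(C)C | starting material
5 | 4-methoxy-2,3-bis(methoxymethoxy)-5-(3-methylbut-2-en-1-yl)benzaldehyde | COc1c(CC=C(C)C)cc(C=O)c(OCOC)c1OCOC | intermediate
6 | racemic 2-[4-methoxy-2,3-bis(methoxymethoxy)-5-(3-methylbut-2-en-1-yl)phenyl]oxirane | COc1c(CC=C(C)C)cc(C2CO2)c(OCOC)c1OCOC | intermediate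
7 | 2-[4-methoxy-2,3-bis(methoxymethoxy)-5-(3-methylbut-2-en-1-yl)phenyl]acetaldehyde (not isolated) | COc1c(CC=C(C)C)cc(CC=O)c(OCOC)c1OCOC | intermediate
8 | 2-[4-methoxy-2,3-bis(methoxymethoxy)-5-(3-methylbut-2-en-1-yl)phenyl]prop-2-enal | COc1c(CC=C(C)C)cc(C(=C)C=O)c(OCOC)c1OCOC | intermediate
9 | 4-hydroxy-6-methyl-2H-pyran-2-one | Cc1cc(O)cc(=O)o1 | starting material
10 | dilithium salt of 9 deprotonated at O4 and at the C6 methyl group (not isolated) | [Li+].[Li+].[CH2-]c1cc([O-])cc(=O)o1 | intermediate
11 | racemic 4-hydroxy-6-(3-Ar-2-hydroxybut-3-en-1-yl)-2H-pyran-2-one | COc1c(CC=C(C)C)cc(C(=C)C(O)Cc2cc(O)cc(=O)o2)c(OCOC)c1OCOC | intermediate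
12 | 4-hydroxy-6-(3-Ar-2-oxobut-3-en-1-yl)-2H-pyran-2-one (cascade precursor) | COc1c(CC=C(C)C)cc(C(=C)C(=O)Cc2cc(O)cc(=O)o2)c(OCOC)c1OCOC | intermediate
13 | methyl 8-Ar-3,5,7-trioxonon-8-enoate, present as magnesium chelate (not isolated) | COC(=O)CC(=O)CC(=O)CC(=O)C(=C)c1cc(CC=C(C)C)c(OC)c(OCOC)c1OCOC | intermediate
14 | 2-Ar-1-(2,4,6-trihydroxyphenyl)prop-2-en-1-one (not isolated) | C=C(C(=O)c1c(O)cc(O)cc1O)c1cc(CC=C(C)C)c(OC)c(OCOC)c1OCOC | intermediate
15 | racemic 5,7-dihydroxy-3-Ar-chroman-4-one (cascade product) | COc1c(CC=C(C)C)cc(C2COc3cc(O)cc(O)c3C2=O)c(OCOC)c1OCOC | intermediate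
16 | racemic 3-[2,3-dihydroxy-4-methoxy-5-(3-methylbut-2-en-1-yl)phenyl]-5,7-dihydroxychroman-4-one | COc1c(CC=C(C)C)cc(C2COc3cc(O)cc(O)c3C2=O)c(O)c1O | intermediate
17 | 3-[4-methoxy-5-(3-methylbut-2-en-1-yl)-2,3-bis(trimethylsilyloxy)phenyl]-4,5,7-tris(trimethylsilyloxy)-2H-chromene | COc1c(CC=C(C)C)cc(C2=C(O[Si](C)(C)C)c3c(O[Si](C)(C)C)cc(O[Si](C)(C)C)cc3OC2)c(O[Si](C)(C)C)c1O[Si](C)(C)C | intermediate
18 | (3R)-3-[4-methoxy-5-(3-methylbut-2-en-1-yl)-2,3-bis(trimethylsilyloxy)phenyl]-5,7-bis(trimethylsilyloxy)chroman-4-one (not isolated) | COc1c(CC=C(C)C)cc([C@@H]2COc3cc(O[Si](C)(C)C)cc(O[Si](C)(C)C)c3C2=O)c(O[Si](C)(C)C)c1O[Si](C)(C)C | intermediate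
19 | (3R)-3-[2,3-dihydroxy-4-methoxy-5-(3-methylbut-2-en-1-yl)phenyl]-5,7-dihydroxychroman-4-one (CNP0141716.1) | COc1c(CC=C(C)C)cc([C@@H]2COc3cc(O)cc(O)c3C2=O)c(O)c1O | target

Total step count: 11. Longest linear sequence: 11 steps (1 → 19).

Steps most likely to fail

Step 8 (the labelled step).
- What may go wrong: carbon nucleophiles of the opened chain, or of a second molecule, may add to the vinyl ketone before ring A exists. The chain may also fold in the aldol sense, or the material may oligomerise.
- Fallback: known chemistry in which ring A is bought instead of built. It sets out from 8 and comes back at 16.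
- Phloroglucinol is converted with MOMCl and NaH into 1,3,5-tris(methoxymethoxy)benzene F1. This is lithiated with n-BuLi (THF, 0 °C) between two acetal oxygens to 2,4,6-tris(methoxymethoxy)phenyllithium F2.
- 1,2-Addition of F2 to 8 at −78 °C should give the racemic doubly activated carbinol F3. MnO2 or Dess–Martin periodinane then gives the aryl 1-arylvinyl ketone F4.
- HCl in MeOH strips all five acetals to the pentahydroxy enone F5. On buffering with NaOAc, F5 closes by the familiar 6-endo-trig oxa-Michael addition and so rejoins the route at 16.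

Step 11.
- What may go wrong: facial selectivity of proton transfer to this crowded, peri-substituted chromene may be poor. Uncatalysed background protonation by adventitious acid may also erode the enantiomeric purity.
- Fallback: the asymmetric protonation is replaced by asymmetric transfer hydrogenation with dynamic kinetic resolution, a reaction demonstrated on racemic isoflavanones. It sets out from 15 and comes back at 19.
- MOMCl and NaH in DMF give the racemic tetrakis-O-MOM isoflavanone F6.
- RuCl[(R,R)-TsDPEN](p-cymene) with HCO2H–Et3N reduces one rapidly equilibrating enantiomer to the cis-(3R,4R)-isoflavan-4-ol F7.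
- Dess–Martin periodinane buffered with NaHCO3 at 0 °C returns the ketone as the (3R)-tetrakis-O-MOM isoflavanone F8 without touching C3.
- Brief treatment with HCl in MeOH at 0 °C → rt gives 19.

Step 7.
- What may go wrong: the oxidant may attack the enolic pyrone or the newly activated methylene. The acidic pyrone may also add to the liberated vinyl ketone during isolation.
- Fallback: the acidic function is removed before the oxidation. It sets out from 11 and comes back at 12.
- Pivaloyl chloride (1.0 equiv) and Et3N in CH2Cl2 at −20 °C acylate only the pyrone oxygen, present as its ammonium salt, to give the 4-O-pivaloyl carbinol F9.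
- Dess–Martin periodinane then gives the neutral, chromatographable 4-O-pivaloyl enone F10.
- F10 is fed directly into the conditions of step 8. Methoxide removes the pivaloyl group first and thereby regenerates 12 in the flask.

Further compounds
F1 | step 8 | 1,3,5-tris(methoxymethoxy)benzene | COCOc1cc(OCOC)cc(OCOC)c1
F2 | step 8 | 2,4,6-tris(methoxymethoxy)phenyllithium | [Li]c1c(OCOC)cc(OCOC)cc1OCOC
F3 | step 8 | racemic 2-Ar-1-[2,4,6-tris(methoxymethoxy)phenyl]prop-2-en-1-ol | C=C(C(O)c1c(OCOC)cc(OCOC)cc1OCOC)c1cc(CC=C(C)C)c(OC)c(OCOC)c1OCOC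
F4 | step 8 | 2-Ar-1-[2,4,6-tris(methoxymethoxy)phenyl]prop-2-en-1-one | C=C(C(=O)c1c(OCOC)cc(OCOC)cc1OCOC)c1cc(CC=C(C)C)c(OC)c(OCOC)c1OCOC
F5 | step 8 | 2-[2,3-dihydroxy-4-methoxy-5-(3-methylbut-2-en-1-yl)phenyl]-1-(2,4,6-trihydroxyphenyl)prop-2-en-1-one | C=C(C(=O)c1c(O)cc(O)cc1O)c1cc(CC=C(C)C)c(OC)c(O)c1O
F6 | step 11 | racemic 5,7-bis(methoxymethoxy)-3-Ar-chroman-4-one | COc1c(CC=C(C)C)cc(C2COc3cc(OCOC)cc(OCOC)c3C2=O)c(OCOC)c1OCOC
F7 | step 11 | (3R,4R)-5,7-bis(methoxymethoxy)-3-Ar-chroman-4-ol (cis) | COc1c(CC=C(C)C)cc([C@@H]2COc3cc(OCOC)cc(OCOC)c3[C@@H]2O)c(OCOC)c1OCOC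
F8 | step 11 | (3R)-5,7-bis(methoxymethoxy)-3-Ar-chroman-4-one | COc1c(CC=C(C)C)cc([C@@H]2COc3cc(OCOC)cc(OCOC)c3C2=O)c(OCOC)c1OCOC
F9 | step 7 | racemic 6-(3-Ar-2-hydroxybut-3-en-1-yl)-2-oxo-2H-pyran-4-yl pivalate | C=C(C(O)Cc1cc(OC(=O)C(C)(C)C)cc(=O)o1)c1cc(CC=C(C)C)c(OC)c(OCOC)c1OCOC
F10 | step 7 | 6-(3-Ar-2-oxobut-3-en-1-yl)-2-oxo-2H-pyran-4-yl pivalate | C=C(C(=O)Cc1cc(OC(=O)C(C)(C)C)cc(=O)o1)c1cc(CC=C(C)C)c(OC)c(OCOC)c1OCOC
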